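The data stem from a simulated flask with made-up constants; scatter was added.

Q, the reagent, has two ways out of these flasks: with Z it gives J and E, and two Q together give X.

the same everywhere: Q 0.0147 M
- dusk: Z 0.0056 M; run made earlier
- noon: Z 0.011 M; run made earlier
- winter: Z 0.019 M; run made earlier
- larch: Z 0.0050 M; time 20 h
- birch: Z 0.010 M; time 20 h
- elm: Z 0.020 M; time 20 h

- dusk (time / h: J / %, Z / %): 1.00: 2.9, 97.5; 2.00: 5.2, 94.2; 4.00: 8.9, 89.9; 8.00: 17.4, 83.4; 15.0: 24.3, 75.2
- noon (time / h: J / %, Z / %): 1.00: 3.8, 97.6; 2.00: 5.4, 94.6; 4.00: 9.9, 90.4; 8.00: 16.1, 82.9; 15.0: 24.4, 76.2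
- winter (time / h: J / %, Z / %): 1.00: 3.5, 97.9; 2.00: 5.6, 94.7; 4.00: 10.0, 90.7; 8.00: 15.0, 84.5; 15.0: 21.5, 78.1

(scatter of a reading: 0.5 percentage points)

- what was read earlier has a scatter of 0.5 percentage points, one standard deviation
- steps thought possible: Z + Q -> J + E; 2 Q -> X
- "hardly changes" means that all values lie within two and a half points (for a concentration: within two and a half percent of the largest)

1. amount of J at the end, in percent of the Z charged for larch, birch, elm, in this order
2. the shape of the row from first to last (falls, then rises / hardly changes / rises, then falls / falls all the way / rises all the way)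

In dusk, J and Z add up to about the charge (24.3 % and 75.2 % at 15.0 h), so each Z lost counts as one J. With z and q the fractions of the charges left, and λ the charge of Z over the charge of Q, the balances read:

dz/dt = −a q z

dq/dt = −q (b q + a λ z)

Setting z/q to one gives 1/q = 1 + Bt, with B = b + aλ, and then:

z = (1 + Bt)^(−a/B)

Of the three runs with readings, dusk carries the smallest charge of Z. There, taking z as the mean of Z and the complement of J, ln z falls by 0.0250 /h up to 4.00 h and by 0.0165 /h from then to 15.0 h. These two rates are aq at mid-interval, so the readings give B = 0.0786 /h, a = 0.0289 /h and b = 0.0676 /h.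

For larch, b/(aλ) = 6.88. This is the split N, the Q going to X per Q going to Z at the start, a selectivity factor for Q. Since B = b(1 + 1/N), and a and b stay as they are at this one charge of Q, the Z charge enters the outcome through N, and N scales inversely with the Z charged: 3.44 for birch, 1.72 for elm. My reckoning for J at 20 h:

larch 29.5 %, birch 28.4 %, elm 26.6 %

As a test, winter (N = 1.81) at 15.0 h comes out at 22.9 % against a mean reading of 21.7 %. One number therefore runs 1.2 percentage points high there, and elm, with a lower N, probably does too. The row still falls, by 2.9 points.

The forecast gives 28.5 %, 27 %, 24.6 % and falls all the way, on the ground that “Larger Z charges also use up more Q”. My reckoning stands 1.00 point above it for larch and 2 points above it for elm.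

The flask gives 29.8 %, 28.3 %, 25.6 %: falls all the way.

    Z + Q → J + E (k = 2.10 /M/h)
    2 Q → X (k = 2.60 /M/h)

In larch, Q goes to X 7.3 times as fast as to Z at the start and 3.6 times as fast at 20.0 h, when 35 % of its Q and 70 % of its Z are left. Larch, read at N = 6.88, has by then spent 5.41 Q on X per Q spent on Z, while elm, at N = 1.72, has spent 1.19, with 24 % of its Q left.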